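The closed, stirred vessel turns starting material into ring and open dimer, and the quantity to watch is open dimer, which rises and then falls.

| setting | blue | ochre | flask |
|---|---|---|---|
| starting material | 13 mM | 30 mM | 20 mM |
| remark | run made earlier | run made earlier |  |
| time |  |  | 8.0 h |

| run | time / h | open dimer / % | ring / % |
|---|---|---|---|
| blue | 0.667 | 21.7 | 8.5 |
| blue | 1.33 | 29.5 | 13.5 |
| blue | 3.00 | 33.8 | 19.8 |
| blue | 6.00 | 30.0 | 25.3 |
| ochre | 0.667 | 38.8 | 7.1 |
| ochre | 1.33 | 47.5 | 10.4 |
| ochre | 3.00 | 49.9 | 14.2 |
| ochre | 6.00 | 44.2 | 18.2 |

(readings scatter by 0.3 percentage points)

- percentages count the starting material that a species holds: one open dimer counts as two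

- the best time, 8.0 h at the latest, for open dimer
- the amount of open dimer, in percent of the starting material charged, at that time

Blue and ochre stand at either end of this flask's charge, and each has its highest reading at 3.00 h: 33.8% and 49.9%. Joining them by a straight line in ln[starting material] gives 42.1% for this flask near that time.

The weak link is that shared reading time. Ochre's reading at 3.00 h stands 2.4 percentage points above the one before it and 5.7 points above the one after it, which points to an ochre peak before that reading. A parabola in ln(time) through the readings at 1.33 h, 3.00 h and 6.00 h puts blue's peak at 2.89 h and 33.8%, and ochre's at 2.44 h and 50.2%. Their difference over the ln of the charge ratio is 20 points: the charge slope, peak open dimer gained per unit of ln[starting material] charged. The slope then puts this flask's peak at 42.3%, and the same join in ln(time) gives 2.65 h.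

The forecast says 42.3% at 2.5 h: “The dimer peak occurs when formation balances reversion”. The flask gives 42.0% at 2.68 h.

    starting material → ring (k = 0.00280 min⁻¹)
    2 starting material ⇌ open dimer (K = 310 M⁻¹, k = 0.350 M⁻¹ min⁻¹)
    starting material + ring → side product (k = 0.190 M⁻¹ min⁻¹)
    starting material ⇌ dormant form (K = 19.0, k = 0.00290 min⁻¹)

The charge slope lands 0.27 points from this flask's maximum. Carried past ochre's charge to the neighbouring flask with 34 mM of starting material, it gives 52.7%. That neighbouring flask reaches 52.6%, and at 8.00 h it holds 41.7% of open dimer.

The numbers in the tables were generated by integration with constants of no real substance.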